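**Retrosynthetic overview**
1. The target is traced back to its penta-O-methyl di-O-acetyl derivative. In that derivative the cycloheptane ring is opened at the bond between its CH(4-methoxyphenyl) carbon and the fused resorcinol ring, which gives an (E)-4-methoxystilbene.
2. Enabling feature: the central benzene ring carries two dihydrofuran rings, fused at its two O–C/C–C edges on either side of the carbon bearing the cycloheptane CH2. Both have the same substituents (4-hydroxyphenyl on O–CH, a 3,5-dioxygenated aryl on the other CH, trans) but opposite configuration (R,R in the free ring, S,S in the ring tied into the cycloheptane).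
3. They are therefore mirror images through the plane containing the CH2-bearing ring carbon and the ring CH para to it. Only the cycloheptane bond breaks this symmetry, so the seco-stilbene is a meso compound with pairwise equivalent annulation sites.
4. Both dihydrofuran rings, each with its aryl C–C3 bond and its O–C2 bond, are made at once by a two-directional oxidative [3+2] annulation of desoxyrhapontigenin with two molecules of pterostilbene.
5. Ring order: the two dihydrofuran rings first (step 1), the cycloheptane ring last (step 3, enantiotopos-selective Friedel–Crafts hydroarylation that sets the absolute configuration).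

Key step: step 1

Remark: the two compounds that precede the cyclisation are meso (achiral), so chirality first appears in step 3. Which antipode of the chiral acid gives the required enantiomer cannot be predicted; it is fixed by a test run, and the route is written for that antipode.
Assumption: desoxyrhapontigenin and pterostilbene are taken as commercial catalogue stilbenes.

**Step 1**
Reactants: 1 desoxyrhapontigenin; 2 pterostilbene (2.4 equiv)
Product: 4 meso-(2S,3S,5R,6R)-3,5-bis(3,5-dimethoxyphenyl)-2,6-bis(4-hydroxyphenyl)-4-[(E)-2-(4-methoxyphenyl)ethenyl]-2,3,5,6-tetrahydrobenzo[1,2-b:5,4-b']difuran, via racemic trans mono-dihydrobenzofuran 3 (not isolated)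
Conditions: RuCl3·3H2O (4.4 equiv), MeOH/H2O 4:1, 35 °C, 2 added over 8 h; chromatography
Reagents that add atoms: none
Why: Biomimetic oxidative phenol–alkenylphenol [3+2] coupling, the reaction type by which oxidants such as RuCl3 turn resveratrol into ε-viniferin, applied twice to one resorcinol ring: trivalent ruthenium oxidises only the conjugated 4-hydroxystyryl phenol of 2 to a phenoxyl radical/phenoxonium species that is electrophilic at the olefinic carbon next to the dimethoxyphenyl ring, and this carbon is attacked by C-4 and then C-6 of the resorcinol ring of 1 (aryl C–C bond). Rearomatisation leaves a p-quinone methide whose exocyclic carbon is captured by the neighbouring resorcinol hydroxyl in a 5-exo-trig oxa-1,6-addition (O–C bond), which closes each of the two dihydrofuran rings. The stereocentres C-3 and C-5 arise in the C–C bond formation without facial control, and C-2 and C-6 are then set trans to them by the adjacent aryl group in the reversible ring closure (thermodynamic control). The two rings form independently, so meso-4 is expected together with its C2-symmetric racemic diastereomer, from which it is separated by chromatography and recognised as the isomer that is not split on a chiral stationary phase. Chemoselectivity is secured by the partners: 1 has no oxidisable 4-hydroxystyryl unit (its 4′-oxygen is methylated), its free resorcinol ring is the most electron-rich arene present and the only one whose adduct can close to a furan, and slow addition of 2 limits self-coupling of the oxidised partner. Regioselectivity for the two positions flanking the styryl carbon over C-2 between the hydroxyls follows the intrinsic preference shown by the resorcinol ring in ε-viniferin formation.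

**Step 2**
Reactants: 4 meso bis(dihydrofuran) diphenol
Product: 5 meso-(2S,3S,5R,6R)-2,6-bis(4-acetoxyphenyl)-3,5-bis(3,5-dimethoxyphenyl)-4-[(E)-2-(4-methoxyphenyl)ethenyl]-2,3,5,6-tetrahydrobenzo[1,2-b:5,4-b']difuran
Conditions: Ac2O, pyridine, DMAP (cat.), CH2Cl2, rt
Reagents that add atoms: acetic anhydride CC(=O)OC(C)=O
Why: Standard DMAP-catalysed O-acetylation of the two remaining phenols; the acetates make the C-2/C-6 aryl groups electron-poor so that the benzylic C–O bonds of the dihydrofuran rings should not ionise under the acid of step 3, and no stereocentre is touched.

**Step 3**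
Reactants: 5 meso diacetate
Product: 6 penta-O-methyl di-O-acetyl derivative of the target (single enantiomer, configuration at all five stereocentres as in the target)
Conditions: chiral imidodiphosphorimidate Brønsted acid (IDPi, 5 mol %), CHCl3, 0 °C to rt
Reagents that add atoms: none
Why: Proposed new method: the confined chiral acid should protonate the 4-methoxystilbene at the olefinic carbon attached to the central ring, giving a 4-methoxybenzyl cation paired with the chiral anion, which is captured in a seven-membered (7-endo) Friedel–Crafts closure by the ortho carbon of one of the two enantiotopic 3,5-dimethoxyphenyl rings; each ring can reach only one face of the cation with the anisyl group pseudo-equatorial (the substrate-controlled outcome of the acid-mediated change of ε-viniferin into ampelopsin B), so the anion's choice of cation face selects the ring, sets the new (S) stereocentre and thereby fixes the absolute configuration of all five centres; closest known reaction types are the chiral-acid-catalysed asymmetric intramolecular hydroarylation of olefins and the achiral acid cyclisation of ε-viniferin-type stilbenes, and what is new is the stilbene/dimethoxyarene pair and the desymmetrisation of a meso substrate.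

**Step 4**
Reactants: 6 cyclised pentamethyl ether diacetate
Product: 7 penta-O-methyl ether of the target (the two 4-hydroxyphenyl groups on the dihydrofuran O–CH carbons free)
Conditions: K2CO3 (0.2 equiv), MeOH/THF, 0 °C to rt, argon
Reagents that add atoms: none
Why: Base-catalysed transesterification (Zemplén-type methanolysis) of the two aryl acetates; methyl ethers, ring system and stereocentres are inert under these conditions.

**Step 5**
Reactants: 7 pentamethyl ether
Product: 8 CNP0136963.1 (target)
Conditions: BBr3 (excess), CH2Cl2, −78 °C to rt; aqueous work-up
Reagents that add atoms: none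
Why: Lewis-acid cleavage of the five aryl methyl ethers with BBr3, a transformation with precedent on methylated ε-viniferin/ampelopsin B frameworks; the cycloheptane stereocentre is held by C–C bonds and cannot ionise, and the trans arrangement in both dihydrofuran rings is the thermodynamic one, so no stereocentre is expected to change.

**Compound list**
1 | desoxyrhapontigenin, (E)-5-[2-(4-methoxyphenyl)ethenyl]benzene-1,3-diol | COc1ccc(/C=C/c2cc(O)cc(O)c2)cc1 | starting material
2 | pterostilbene, (E)-4-[2-(3,5-dimethoxyphenyl)ethenyl]phenol | COc1cc(/C=C/c2ccc(O)cc2)cc(OC)c1 | starting material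
3 | racemic trans-(2S*,3S*)-3-(3,5-dimethoxyphenyl)-2-(4-hydroxyphenyl)-4-[(E)-2-(4-methoxyphenyl)ethenyl]-2,3-dihydro-1-benzofuran-6-ol (one enantiomer drawn) | COc1ccc(/C=C/c2cc(O)cc3c2[C@H](c2cc(OC)cc(OC)c2)[C@@H](c2ccc(O)cc2)O3)cc1 | intermediate
4 | meso-(2S,3S,5R,6R)-3,5-bis(3,5-dimethoxyphenyl)-2,6-bis(4-hydroxyphenyl)-4-[(E)-2-(4-methoxyphenyl)ethenyl]-2,3,5,6-tetrahydrobenzo[1,2-b:5,4-b']difuran | COc1ccc(/C=C/c2c3c(cc4c2[C@@H](c2cc(OC)cc(OC)c2)[C@H](c2ccc(O)cc2)O4)O[C@H](c2ccc(O)cc2)[C@H]3c2cc(OC)cc(OC)c2)cc1 | intermediate
5 | meso-(2S,3S,5R,6R)-2,6-bis(4-acetoxyphenyl)-3,5-bis(3,5-dimethoxyphenyl)-4-[(E)-2-(4-methoxyphenyl)ethenyl]-2,3,5,6-tetrahydrobenzo[1,2-b:5,4-b']difuran | COc1ccc(/C=C/c2c3c(cc4c2[C@@H](c2cc(OC)cc(OC)c2)[C@H](c2ccc(OC(C)=O)cc2)O4)O[C@H](c2ccc(OC(C)=O)cc2)[C@H]3c2cc(OC)cc(OC)c2)cc1 | intermediate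
6 | target skeleton as penta-O-methyl di-O-acetyl derivative: (S)-CH(4-methoxyphenyl) in the cycloheptane ring, four resorcinol oxygens methylated, (2S,3S)-dihydrofuran fused into the cycloheptane and free (2R,3R)-dihydrofuran each with 4-acetoxyphenyl on O–CH | COc1ccc([C@@H]2Cc3c4c(cc5c3[C@@H](c3cc(OC)cc(OC)c3)[C@H](c3ccc(OC(C)=O)cc3)O5)O[C@H](c3ccc(OC(C)=O)cc3)[C@H]4c3cc(OC)cc(OC)c32)cc1 | intermediate
7 | penta-O-methyl ether of the target (as 6 with both acetates replaced by free phenols) | COc1ccc([C@@H]2Cc3c4c(cc5c3[C@@H](c3cc(OC)cc(OC)c3)[C@H](c3ccc(O)cc3)O5)O[C@H](c3ccc(O)cc3)[C@H]4c3cc(OC)cc(OC)c32)cc1 | intermediate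
8 | CNP0136963.1, the nonaphenolic resveratrol trimer with (S)-CH(4-hydroxyphenyl) in the cycloheptane ring, (2S,3S)-dihydrofuran in the fused system and free (2R,3R)-dihydrofuran | Oc1ccc([C@@H]2Cc3c4c(cc5c3[C@@H](c3cc(O)cc(O)c3)[C@H](c3ccc(O)cc3)O5)O[C@H](c3ccc(O)cc3)[C@H]4c3cc(O)cc(O)c32)cc1 | target

Total step count: 5. Longest linear sequence: 5 steps (both starting materials enter in step 1).

**Steps most likely to fail**

Step 3 (proposed new method). The chiral anion may fail to tell the two enantiotopic dimethoxyphenyl rings apart, giving low enantiomeric purity, or the acid strength needed may start to open a dihydrofuran ring. Fallback with known chemistry: set out from 5 and cyclise it with an achiral acid (TsOH·H2O, CH2Cl2, rt), the acid-mediated stilbene-to-cycloheptane closure known for ε-viniferin-type compounds. This should give 6 together with an equal amount of its mirror image, ent-6 F1. The two are separated by preparative chromatography on a chiral polysaccharide phase, and the route is rejoined at 6.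

Step 1 (key step). The oxidised form of 2 may be consumed by self-coupling faster than it is captured by 1, attack may occur at C-2 between the hydroxyls, and the two ring closures may favour the C2-symmetric diastereomer. Fallback: give up the two-directional annulation and build the rings one at a time, each time with the nucleophile in excess, closing the cycloheptane ring in between. From 1 (3 equiv) and 2 (1 equiv) under the conditions of step 1 the mono-adduct 3 is isolated as the racemate and unchanged 1 is recovered. Acid (HCl in MeOH or TsOH, rt) converts 3 into the racemic tetracyclic cycloheptane-fused dihydrobenzofuranol F2. A second oxidative [3+2] annulation of F2 (in excess) with 2 then takes place at the one ring position flanked by the CH2-bearing carbon and the free hydroxyl. After separation from its epimers this should give racemic 7, that is 7 together with ent-7 F3. Resolution on a chiral stationary phase returns the route at 7, and step 5 follows.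

Step 5. HBr and the Lewis acid may open the free dihydrofuran ring by heterolysis of its benzylic C–O bond once the 4-oxyphenyl group on that carbon is electron-rich, or cleavage of the five ethers may stay incomplete. Fallback: invert the order of the deprotections so that the electron-withdrawing acetates are still in place during the Lewis-acid step. Set out from 6 and treat it with BBr3 (CH2Cl2, −78 to 0 °C), which should give the di-O-acetyl heptaphenol F4. Methanolysis as in step 4 (K2CO3 cat., MeOH) then gives 8. Any acetate lost early is of no consequence for the product, because the last operation removes both.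

**Further compounds**
F1 | step 3 | ent-6, mirror image of the penta-O-methyl di-O-acetyl derivative 6 | COc1ccc([C@H]2Cc3c4c(cc5c3[C@H](c3cc(OC)cc(OC)c3)[C@@H](c3ccc(OC(C)=O)cc3)O5)O[C@@H](c3ccc(OC(C)=O)cc3)[C@@H]4c3cc(OC)cc(OC)c32)cc1
F2 | step 1 | racemic cycloheptane-fused dihydrobenzofuranol from 3 (tri-O-methyl ampelopsin B type, relative configuration as in the target, one enantiomer drawn) | COc1ccc([C@@H]2Cc3cc(O)cc4c3[C@H](c3cc(OC)cc(OC)c32)[C@@H](c2ccc(O)cc2)O4)cc1
F3 | step 1 | ent-7, mirror image of the penta-O-methyl ether 7 | COc1ccc([C@H]2Cc3c4c(cc5c3[C@H](c3cc(OC)cc(OC)c3)[C@@H](c3ccc(O)cc3)O5)O[C@@H](c3ccc(O)cc3)[C@@H]4c3cc(OC)cc(OC)c32)cc1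
F4 | step 5 | di-O-acetyl heptaphenol (target with both 4-hydroxyphenyl groups on the dihydrofuran O–CH carbons acetylated) | Oc1ccc([C@@H]2Cc3c4c(cc5c3[C@@H](c3cc(O)cc(O)c3)[C@H](c3ccc(OC(C)=O)cc3)O5)O[C@H](c3ccc(OC(C)=O)cc3)[C@H]4c3cc(O)cc(O)c32)cc1
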